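In a closed, stirred vessel, a molecule of substrate meets two forks. At the first it goes to side product or down the path to target. At the second, target either stays or goes on to over-reaction product. In the runs, side product levels off within the scatter, while over-reaction product keeps growing and target falls at the later readings. We assume that target costs one partner and side product two, as the rise of side product with partner suggests.

| flask | substrate | partner | remark | time |
|---|---|---|---|---|
| noon | 1 mM | 2.4 equiv | run made earlier |  |
| autumn | 1 mM | 3.1 equiv | run made earlier |  |
| midnight | 1 mM | 3.8 equiv | run made earlier |  |
| green | 1.0 mM | 2.00 equiv |  | 2.0 min |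
| violet | 1.0 mM | 3.00 equiv |  | 2.0 min |
| blue | 1.0 mM | 4.50 equiv |  | 2.0 min |

| run | time / s | side product / % | substrate / % | target / % | over-reaction product / % |
|---|---|---|---|---|---|
| noon | 10.0 | 18 | 32 | 43 | 5 |
| noon | 12.0 | 18 | 24 | 51 | 7 |
| noon | 25.0 | 26 | 12 | 56 | 8 |
| noon | 40.0 | 26 | 6 | 52 | 18 |
| noon | 80.0 | 26 | 2 | 47 | 28 |
| autumn | 10.0 | 25 | 20 | 51 | 5 |
| autumn | 20.0 | 30 | 3 | 54 | 14 |
| autumn | 40.0 | 30 | 1 | 49 | 24 |
| autumn | 60.0 | 30 | 0 | 34 | 31 |
| autumn | 80.0 | 34 | 1 | 33 | 38 |
| midnight | 10.0 | 32 | 13 | 49 | 8 |
| midnight | 12.0 | 36 | 10 | 48 | 12 |
| midnight | 25.0 | 36 | 3 | 43 | 17 |
| midnight | 40.0 | 38 | 5 | 35 | 26 |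
| midnight | 80.0 | 37 | 4 | 20 | 44 |

(each reading ± 2 percentage points)



* which of these there is most of at the end, counted by the substrate in it, green (target / side product / over-reaction product / substrate)
* which of these there is most of at the end, counted by the substrate in it, violet (target / side product / over-reaction product / substrate)
* which of these there is most of at the end, counted by the substrate in it, blue (target / side product / over-reaction product / substrate)
* amount of the one of these that there is most of at the end, in percent of the substrate charged, green
* amount of the one of these that there is most of at the end, in percent of the substrate charged, violet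
* amount of the one of these that there is most of at the end, in percent of the substrate charged, blue

For the first fork we take side product over the rest of the substrate, divided by the equivalents of partner, and call it the fork ratio, a selectivity factor per equivalent. The last readings of the earlier runs give on average 0.156.

Violet looks nearly like autumn, with 3.00 equiv of partner against 3.1 equiv. At its last reading, 80.0 s, autumn held 33% target and 38% over-reaction product. Violet is read later, at 2.0 min, so we expect it further along the second fork.

Our reckoning for violet, scaling autumn's second fork by time and spare partner:

Side share = odds over one plus odds, with odds = fork ratio × equivalents: 31.8%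

Spare partner = equivalents − one − side share: 1.68 equivalents; autumn 1.77

Autumn's loss exponent = ln((target + over-reaction product) / target): 0.766

Violet's exponent = autumn's × time ratio × spare ratio: 1.09

Target = (one − side share) × exp(−exponent): 22.9%; over-reaction product 45.2%

The same steps give green a side share of 23.7%, target 46.5% and over-reaction product 29.7%, so we expect target to lead. Blue gets a side share of 41.2% and over-reaction product 50.8%, ahead by 9.6 percentage points.

The forecast gave target at 47% in green, over-reaction product at 43% in violet, and over-reaction product at 48% in blue, “above side product at about 41%”; its violet figure is lower than ours, and its blue figure too.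

The flasks give target at 48.9% in green, over-reaction product at 45.8% in violet and over-reaction product at 51.2% in blue.

    substrate + partner → target (k = 48.0 M⁻¹ s⁻¹)
    substrate + 2 partner → side product (k = 9200 M⁻² s⁻¹)
    partner + target → over-reaction product (k = 6.60 M⁻¹ s⁻¹)

Blue's side product stands at 41.8%, against our share of 41.2%. The neighbouring flask is blue with 11.0 equiv of partner. There the fork ratio gives odds of 1.71 and a side share of 63.1%, which leaves 36.9% for the path through target. That flask holds 66.0% side product, more than its 33.9% over-reaction product.

The readings were computed from invented constants; the scatter is artificial.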